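**Retrosynthetic overview**

1. Kushenol X ⇐ O5 desilylation ⇐ ring C closed last: acid frees the O1 phenol, which opens a (2R,3S)-chalcone epoxide 6-endo (O5 held as a TIPS ether, all other phenols as MOM ethers).
2. Epoxide ⇐ La/BINOL epoxidation of a chalcone ⇐ ring-A aryllithium + ring-B cinnamoyl Weinreb amide (bis-MOM resorcinol → bromide → Heck).
3. Lavandulyl chain built on ring A by three boron-to-carbon 1,2-shifts: Zweifel isopropenylation ⇐ enantioselective Pd conjunctive coupling (key step, sets the side-chain stereocentre) ⇐ ArLi/ClCH2Bpin homologation.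
4. Ring-A core ⇐ resorcinol: MOM protection, Ir C–H borylation/oxidation (third oxygen), TIPS protection.
5. Ring order: rings A and B come from resorcinol; ring C is the only ring formed.

Assumption: the target is made exactly as drawn, i.e. (2R,3R) in ring C and (R) at the side-chain carbon.

**Route**

Step 1
Reactants: 1 resorcinol
Product: 2 1,3-bis(methoxymethoxy)benzene
Conditions: NaH, MOMCl, DMF, 0 °C → rt
Reagents that add atoms: chloromethyl methyl ether COCCl
Why: Williamson-type O-alkylation of both phenoxides (MOM protection) gives two equal acid-labile directing groups, and this one ether serves both ring A and ring B.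

Step 2
Reactants: 2 1,3-bis(methoxymethoxy)benzene
Product: 4 3,5-bis(methoxymethoxy)phenol, via arylboronic ester 3 (not isolated)
Conditions: [Ir(OMe)(cod)]2 (1.5 mol %), 4,4′-di-tert-butyl-2,2′-bipyridine (3 mol %), B2pin2 (0.55 equiv), cyclohexane, 80 °C; then 30 % H2O2, NaOH, THF/H2O, 0 °C
Reagents that add atoms: bis(pinacolato)diboron CC1(C)OB(OC1(C)C)B1OC(C)(C)C(C)(C)O1 (boron of 3); hydrogen peroxide OO
Why: Sterically controlled Ir-catalysed C–H borylation goes to the only C–H not flanked by an OMOM group, and peroxide oxidation (aryl shift from boron to oxygen) gives the phenol in the same flask.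

Step 3
Reactants: 4 3,5-bis(methoxymethoxy)phenol
Product: 5 [3,5-bis(methoxymethoxy)phenoxy]tri(propan-2-yl)silane
Conditions: NaH, i-Pr3SiCl, THF, 0 °C → rt
Reagents that add atoms: chlorotri(propan-2-yl)silane CC(C)[Si](Cl)(C(C)C)C(C)C
Why: Silyl ether formation on the one free phenol; the TIPS ether survives organolithiums and the later acid step, so this oxygen (the future O5) cannot take part in ring closure.

Step 4
Reactants: 5 [3,5-bis(methoxymethoxy)phenoxy]tri(propan-2-yl)silane
Product: 8 2-({2,6-bis(methoxymethoxy)-4-[(triisopropylsilyl)oxy]phenyl}methyl)-4,4,5,5-tetramethyl-1,3,2-dioxaborolane, via aryllithium 6 (not isolated), via chloromethyl borate complex 7 (not isolated)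
Conditions: n-BuLi, THF, 0 °C; ClCH2Bpin, −78 °C → rt
Reagents that add atoms: n-butyllithium CCCC[Li] (lithium of 6 and 7); 2-(chloromethyl)-4,4,5,5-tetramethyl-1,3,2-dioxaborolane ClCB1OC(C)(C)C(C)(C)O1
Why: Directed ortho-metalation between the two OMOM groups, then borate formation and a Matteson-type 1,2-shift of the aryl group from boron to carbon with loss of chloride makes the Ar–CH2 bond.

Step 5
Reactants: 8 benzylic pinacol boronic ester; 9 1-bromo-2-methylprop-1-ene
Product: 11 2-[(2R)-1-{2,6-bis(methoxymethoxy)-4-[(triisopropylsilyl)oxy]phenyl}-5-methylhex-4-en-2-yl]-4,4,5,5-tetramethyl-1,3,2-dioxaborolane, via vinyl borate complex 10 (not isolated)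
Conditions: CH2=CHMgBr, THF, 0 °C → rt; then NaOTf, Pd(OAc)2 (3 mol %), Mandyphos-type ligand (Sp,Sp)-1,1′-bis[bis(4-methoxy-3,5-dimethylphenyl)phosphino]-2,2′-bis[(R)-α-(dimethylamino)benzyl]ferrocene (3.6 mol %; the mirror-image ligand is used if a first run, checked by oxidation of a sample to the carbinol, shows the opposite sense), 9, THF/DMSO, 40 °C
Reagents that add atoms: vinylmagnesium bromide C=C[Mg]Br
Why: Proposed new method: an enantioselective Pd-catalysed conjunctive cross-coupling with a benzylic migrating group, in which the cationic alkenyl–divalent-palladium complex binds the vinyl group of borate 10, the electron-rich benzyl carbon shifts 1,2 from boron to the α-carbon anti to palladium on the face chosen by the ligand (setting the (R)-centre), and reductive elimination joins the CH2 to the 2-methylpropenyl group to finish the prenyl arm; the closest known reaction type is the Pd/Mandyphos conjunctive coupling of alkyl- and aryl-migrating vinyl borates with aryl or alkenyl triflates and bromides, to my knowledge not demonstrated for a benzylic migrating group, where direct benzyl transmetalation could compete.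

Step 6
Reactants: 11 (R)-secondary boronic ester
Product: 14 2-[(2R)-5-methyl-2-(prop-1-en-2-yl)hex-4-en-1-yl]-1,3-bis(methoxymethoxy)-5-[(triisopropylsilyl)oxy]benzene, via isopropenyl borate complex 12 (not isolated), via iodoalkyl boronic ester 13 (not isolated)
Conditions: CH2=C(CH3)Br, t-BuLi, Et2O, −78 °C; 11, THF, −78 °C; I2, MeOH, −78 °C; NaOMe, MeOH, −78 °C → rt
Reagents that add atoms: isopropenyllithium [Li]C(C)=C (made in the flask from 2-bromopropene C=C(C)Br and t-BuLi); iodine II (iodine of 13)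
Why: Zweifel olefination: iodonium formation on the alkenyl borate triggers a stereoretentive 1,2-shift of the secondary carbon from boron to carbon, and methoxide-induced anti-elimination of boron and iodide gives the isopropenyl group with the (R)-centre intact.

Step 7
Reactants: 2 1,3-bis(methoxymethoxy)benzene
Product: 15 1-bromo-2,4-bis(methoxymethoxy)benzene
Conditions: N-bromosuccinimide, MeCN, 0 °C
Reagents that add atoms: N-bromosuccinimide O=C1CCC(=O)N1Br
Why: Electrophilic aromatic bromination goes para to one OMOM and ortho to the other, because the position between the two OMOM groups is hindered.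

Step 8
Reactants: 15 1-bromo-2,4-bis(methoxymethoxy)benzene; 16 N-methoxy-N-methylprop-2-enamide
Product: 17 (2E)-3-[2,4-bis(methoxymethoxy)phenyl]-N-methoxy-N-methylprop-2-enamide
Conditions: Pd(OAc)2 (5 mol %), P(o-tol)3 (10 mol %), Et3N, DMF, 100 °C
Reagents that add atoms: none
Why: Mizoroki–Heck reaction (oxidative addition to zerovalent palladium, syn-insertion, syn-β-hydride elimination) gives the E-cinnamoyl Weinreb amide.

Step 9
Reactants: 14 lavandulyl arene; 17 cinnamoyl Weinreb amide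
Product: 20 (2E)-1-{2,4-bis(methoxymethoxy)-3-[(2R)-5-methyl-2-(prop-1-en-2-yl)hex-4-en-1-yl]-6-[(triisopropylsilyl)oxy]phenyl}-3-[2,4-bis(methoxymethoxy)phenyl]prop-2-en-1-one, via aryllithium 18 (not isolated), via tetrahedral lithium adduct 19 (not isolated)
Conditions: s-BuLi, TMEDA, THF, −78 → −40 °C; 17, −78 → 0 °C; aq. NH4Cl
Reagents that add atoms: sec-butyllithium CCC(C)[Li] (lithium of 18 and 19)
Why: MOM-directed ortho-lithiation at the only ring C–H left (the two are equivalent), then Weinreb ketone synthesis, where the chelated tetrahedral adduct stops over-addition and conjugate addition, gives the E-chalcone with the ketone flanked by the OMOM next to the side chain and by the OTIPS group.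

Step 10
Reactants: 20 chalcone
Product: 21 {2,4-bis(methoxymethoxy)-3-[(2R)-5-methyl-2-(prop-1-en-2-yl)hex-4-en-1-yl]-6-[(triisopropylsilyl)oxy]phenyl}{(2R,3S)-3-[2,4-bis(methoxymethoxy)phenyl]oxiran-2-yl}methanone
Conditions: La(OiPr)3 (10 mol %), (S)-BINOL (10 mol %), Ph3As=O (10 mol %), t-BuOOH (decane), 4 Å molecular sieves, THF, rt; filtration through Et3N-deactivated silica
Reagents that add atoms: tert-butyl hydroperoxide CC(C)(C)OO
Why: Lanthanum–BINOL-catalysed nucleophilic (Weitz–Scheffer type) epoxidation: the metal-bound hydroperoxide adds only to the enone, leaving the two side-chain alkenes, and the ligand sets the trans-(2R,3S) epoxide (this sense is assigned to (S)-BINOL from memory of the parent chalcone; (R)-BINOL is used if it proves reversed).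

Step 11
Reactants: 21 epoxy ketone
Product: 23 (2R,3R)-2-(2,4-dihydroxyphenyl)-3,7-dihydroxy-8-[(2R)-5-methyl-2-(prop-1-en-2-yl)hex-4-en-1-yl]-5-[(triisopropylsilyl)oxy]-2,3-dihydro-4H-chromen-4-one, via phenolic epoxy ketone 22 (not isolated)
Conditions: HCl (2 M), MeOH/THF, 0 → 40 °C
Reagents that add atoms: none
Why: Acid-catalysed acetal exchange removes the four MOM groups and opens the epoxide at the benzylic carbon stabilised by the 2,4-dioxygenated ring; of the two ketone-flanking oxygens only O1 is free (O5 is still silylated), so it closes ring C 6-endo at C2 with inversion or, if the cation is free, under thermodynamic trans control, while C3 keeps the epoxide configuration, giving (2R,3R).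

Step 12
Reactants: 23 5-O-TIPS kushenol X
Product: 24 kushenol X
Conditions: Bu4NF, AcOH, THF, 0 °C
Reagents that add atoms: none
Why: Fluoride cleaves the aryl Si–O bond (desilylation), and the AcOH buffer protonates the phenoxide at once so the base-sensitive flavanonol and its stereocentres are not disturbed.

**Compound list**

1 | resorcinol (benzene-1,3-diol) | Oc1cccc(O)c1 | starting material
2 | 1,3-bis(methoxymethoxy)benzene | COCOc1cccc(OCOC)c1 | intermediate
3 | 2-[3,5-bis(methoxymethoxy)phenyl]-4,4,5,5-tetramethyl-1,3,2-dioxaborolane | COCOc1cc(OCOC)cc(c1)B1OC(C)(C)C(C)(C)O1 | intermediate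
4 | 3,5-bis(methoxymethoxy)phenol | COCOc1cc(O)cc(OCOC)c1 | intermediate
5 | [3,5-bis(methoxymethoxy)phenoxy]tri(propan-2-yl)silane | COCOc1cc(OCOC)cc(O[Si](C(C)C)(C(C)C)C(C)C)c1 | intermediate
6 | {2,6-bis(methoxymethoxy)-4-[(triisopropylsilyl)oxy]phenyl}lithium | [Li]c1c(OCOC)cc(O[Si](C(C)C)(C(C)C)C(C)C)cc1OCOC | intermediate
7 | lithium (chloromethyl){2,6-bis(methoxymethoxy)-4-[(triisopropylsilyl)oxy]phenyl}(pinacolato)borate | [Li+].ClC[B-]1(OC(C)(C)C(C)(C)O1)c2c(OCOC)cc(O[Si](C(C)C)(C(C)C)C(C)C)cc2OCOC | intermediate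
8 | 2-({2,6-bis(methoxymethoxy)-4-[(triisopropylsilyl)oxy]phenyl}methyl)-4,4,5,5-tetramethyl-1,3,2-dioxaborolane | CC1(C)OB(Cc2c(OCOC)cc(O[Si](C(C)C)(C(C)C)C(C)C)cc2OCOC)OC1(C)C | intermediate
9 | 1-bromo-2-methylprop-1-ene | CC(C)=CBr | starting material
10 | bromomagnesium ({2,6-bis(methoxymethoxy)-4-[(triisopropylsilyl)oxy]phenyl}methyl)(ethenyl)(pinacolato)borate | C=C[B-]1(Cc2c(OCOC)cc(O[Si](C(C)C)(C(C)C)C(C)C)cc2OCOC)OC(C)(C)C(C)(C)O1.[Mg+]Br | intermediate
11 | 2-[(2R)-1-{2,6-bis(methoxymethoxy)-4-[(triisopropylsilyl)oxy]phenyl}-5-methylhex-4-en-2-yl]-4,4,5,5-tetramethyl-1,3,2-dioxaborolane | CC1(C)OB(OC1(C)C)[C@H](CC=C(C)C)Cc2c(OCOC)cc(O[Si](C(C)C)(C(C)C)C(C)C)cc2OCOC | intermediate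
12 | lithium [(2R)-1-{2,6-bis(methoxymethoxy)-4-[(triisopropylsilyl)oxy]phenyl}-5-methylhex-4-en-2-yl](prop-1-en-2-yl)(pinacolato)borate | [Li+].C=C(C)[B-]1(OC(C)(C)C(C)(C)O1)[C@H](CC=C(C)C)Cc2c(OCOC)cc(O[Si](C(C)C)(C(C)C)C(C)C)cc2OCOC | intermediate
13 | 2-[(3R)-4-{2,6-bis(methoxymethoxy)-4-[(triisopropylsilyl)oxy]phenyl}-1-iodo-2-methyl-3-(3-methylbut-2-en-1-yl)butan-2-yl]-4,4,5,5-tetramethyl-1,3,2-dioxaborolane (C2 epimers) | CC(CI)(B1OC(C)(C)C(C)(C)O1)[C@H](CC=C(C)C)Cc2c(OCOC)cc(O[Si](C(C)C)(C(C)C)C(C)C)cc2OCOC | intermediate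
14 | 2-[(2R)-5-methyl-2-(prop-1-en-2-yl)hex-4-en-1-yl]-1,3-bis(methoxymethoxy)-5-[(triisopropylsilyl)oxy]benzene | C=C(C)[C@H](CC=C(C)C)Cc1c(OCOC)cc(O[Si](C(C)C)(C(C)C)C(C)C)cc1OCOC | intermediate
15 | 1-bromo-2,4-bis(methoxymethoxy)benzene | COCOc1ccc(Br)c(OCOC)c1 | intermediate
16 | N-methoxy-N-methylprop-2-enamide | C=CC(=O)N(C)OC | starting material
17 | (2E)-3-[2,4-bis(methoxymethoxy)phenyl]-N-methoxy-N-methylprop-2-enamide | CON(C)C(=O)/C=C/c1ccc(OCOC)cc1OCOC | intermediate
18 | {2,4-bis(methoxymethoxy)-3-[(2R)-5-methyl-2-(prop-1-en-2-yl)hex-4-en-1-yl]-6-[(triisopropylsilyl)oxy]phenyl}lithium | [Li]c1c(OCOC)c(C[C@@H](CC=C(C)C)C(C)=C)c(OCOC)cc1O[Si](C(C)C)(C(C)C)C(C)C | intermediate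
19 | lithium (2E)-1-{2,4-bis(methoxymethoxy)-3-[(2R)-5-methyl-2-(prop-1-en-2-yl)hex-4-en-1-yl]-6-[(triisopropylsilyl)oxy]phenyl}-3-[2,4-bis(methoxymethoxy)phenyl]-1-[methoxy(methyl)amino]prop-2-en-1-olate | [Li+].[O-]C(/C=C/c1ccc(OCOC)cc1OCOC)(N(C)OC)c1c(OCOC)c(C[C@@H](CC=C(C)C)C(C)=C)c(OCOC)cc1O[Si](C(C)C)(C(C)C)C(C)C | intermediate
20 | (2E)-1-{2,4-bis(methoxymethoxy)-3-[(2R)-5-methyl-2-(prop-1-en-2-yl)hex-4-en-1-yl]-6-[(triisopropylsilyl)oxy]phenyl}-3-[2,4-bis(methoxymethoxy)phenyl]prop-2-en-1-one | O=C(/C=C/c1ccc(OCOC)cc1OCOC)c1c(OCOC)c(C[C@@H](CC=C(C)C)C(C)=C)c(OCOC)cc1O[Si](C(C)C)(C(C)C)C(C)C | intermediate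
21 | {2,4-bis(methoxymethoxy)-3-[(2R)-5-methyl-2-(prop-1-en-2-yl)hex-4-en-1-yl]-6-[(triisopropylsilyl)oxy]phenyl}{(2R,3S)-3-[2,4-bis(methoxymethoxy)phenyl]oxiran-2-yl}methanone | O=C([C@@H]1O[C@H]1c2ccc(OCOC)cc2OCOC)c1c(OCOC)c(C[C@@H](CC=C(C)C)C(C)=C)c(OCOC)cc1O[Si](C(C)C)(C(C)C)C(C)C | intermediate
22 | {2,4-dihydroxy-3-[(2R)-5-methyl-2-(prop-1-en-2-yl)hex-4-en-1-yl]-6-[(triisopropylsilyl)oxy]phenyl}[(2R,3S)-3-(2,4-dihydroxyphenyl)oxiran-2-yl]methanone | O=C([C@@H]1O[C@H]1c2ccc(O)cc2O)c1c(O)c(C[C@@H](CC=C(C)C)C(C)=C)c(O)cc1O[Si](C(C)C)(C(C)C)C(C)C | intermediate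
23 | (2R,3R)-2-(2,4-dihydroxyphenyl)-3,7-dihydroxy-8-[(2R)-5-methyl-2-(prop-1-en-2-yl)hex-4-en-1-yl]-5-[(triisopropylsilyl)oxy]-2,3-dihydro-4H-chromen-4-one | C=C(C)[C@H](CC=C(C)C)Cc1c(O)cc(O[Si](C(C)C)(C(C)C)C(C)C)c2c1O[C@H](c1ccc(O)cc1O)[C@@H](O)C2=O | intermediate
24 | kushenol X, (2R,3R)-2-(2,4-dihydroxyphenyl)-3,5,7-trihydroxy-8-[(2R)-5-methyl-2-(prop-1-en-2-yl)hex-4-en-1-yl]-2,3-dihydro-4H-chromen-4-one | C=C(C)[C@H](CC=C(C)C)Cc1c(O)cc(O)c2c1O[C@H](c1ccc(O)cc1O)[C@@H](O)C2=O | target

**Step count and risks**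

Total: 12 steps. Longest linear sequence: 10 steps (steps 1–6 and 9–12); steps 7 and 8 form the ring-B branch.

The three steps most likely to fail:

Step 5 (the proposed new conjunctive coupling). The benzyl group may transmetalate directly to palladium instead of shifting, or the selectivity may be low. The fallback is known lithiation–borylation chemistry; it sets out from 8 and comes back at 11. Bought 4-methylpent-3-en-1-ol is carbamoylated (NaH, i-Pr2NCOCl, THF) to 4-methylpent-3-en-1-yl N,N-di(propan-2-yl)carbamate F1. s-BuLi/(−)-sparteine in Et2O at −78 °C removes the pro-S hydrogen and gives the configurationally stable (S)-1-lithio-4-methylpent-3-en-1-yl N,N-di(propan-2-yl)carbamate F2. Boronic ester 8 is added and is taken up with retention to give the lithium borate complex F3. MgBr2·OEt2 and warming to reflux bring about the 1,2-shift of the benzylic carbon with inversion at the carbamate carbon and loss of the carbamate, which gives 11 with the same (R) configuration.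

Step 9 (lithiation next to the bulky OTIPS group, then acylation). Deprotonation may be slow or the silyl group may migrate from oxygen to carbon. The fallback sets out from 14 and comes back at 18. N-Iodosuccinimide in MeCN at 0 °C iodinates the only free ring position (the tri-oxygenated arene is far more reactive than the two alkenes) and gives 1-iodo-2,4-bis(methoxymethoxy)-3-[(2R)-5-methyl-2-(prop-1-en-2-yl)hex-4-en-1-yl]-6-[(triisopropylsilyl)oxy]benzene F4. n-BuLi in THF at −78 °C then makes aryllithium 18 by iodine–lithium exchange instead of deprotonation, and 18 is acylated with 17 as in step 9.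

Step 11 (acid-triggered ring closure with loss of four MOM groups). The side-chain alkenes next to the free 7-OH may cyclise or add HCl, and the opened epoxide may rearrange. The fallback separates ring closure from deprotection and avoids protic acid; it sets out from 21 and comes back at 23. MgBr2·OEt2 in CH2Cl2/Et2O (0 °C → rt) chelates the ketone and the flanking MOM oxygen, removes only that MOM group, and opens the epoxide with bromide at the benzylic carbon to give (2S)-3-bromo-3-[2,4-bis(methoxymethoxy)phenyl]-2-hydroxy-1-{2-hydroxy-4-(methoxymethoxy)-3-[(2R)-5-methyl-2-(prop-1-en-2-yl)hex-4-en-1-yl]-6-[(triisopropylsilyl)oxy]phenyl}propan-1-one F5 (not isolated). The freed O1 phenol displaces the easily ionised benzylic bromide and gives the trans-flavanonol (2R,3R)-2-[2,4-bis(methoxymethoxy)phenyl]-3-hydroxy-7-(methoxymethoxy)-8-[(2R)-5-methyl-2-(prop-1-en-2-yl)hex-4-en-1-yl]-5-[(triisopropylsilyl)oxy]-2,3-dihydro-4H-chromen-4-one F6. The three remaining aryl MOM ethers are then removed with TMSOTf/2,2′-bipyridyl in CH2Cl2 at 0 °C and aqueous work-up, which gives 23.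

**Further compounds**

F1 | step 5 | 4-methylpent-3-en-1-yl N,N-di(propan-2-yl)carbamate | CC(C)=CCCOC(=O)N(C(C)C)C(C)C
F2 | step 5 | (S)-1-lithio-4-methylpent-3-en-1-yl N,N-di(propan-2-yl)carbamate | [Li][C@@H](CC=C(C)C)OC(=O)N(C(C)C)C(C)C
F3 | step 5 | lithium borate complex of F2 and 8 | [Li+].CC(C)N(C(C)C)C(=O)O[C@H](CC=C(C)C)[B-]1(Cc2c(OCOC)cc(O[Si](C(C)C)(C(C)C)C(C)C)cc2OCOC)OC(C)(C)C(C)(C)O1
F4 | step 9 | 1-iodo-2,4-bis(methoxymethoxy)-3-[(2R)-5-methyl-2-(prop-1-en-2-yl)hex-4-en-1-yl]-6-[(triisopropylsilyl)oxy]benzene | C=C(C)[C@H](CC=C(C)C)Cc1c(OCOC)cc(O[Si](C(C)C)(C(C)C)C(C)C)c(I)c1OCOC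
F5 | step 11 | (2S)-3-bromo-3-[2,4-bis(methoxymethoxy)phenyl]-2-hydroxy-1-{2-hydroxy-4-(methoxymethoxy)-3-[(2R)-5-methyl-2-(prop-1-en-2-yl)hex-4-en-1-yl]-6-[(triisopropylsilyl)oxy]phenyl}propan-1-one (C3 epimers) | O=C([C@H](O)C(Br)c2ccc(OCOC)cc2OCOC)c1c(O)c(C[C@@H](CC=C(C)C)C(C)=C)c(OCOC)cc1O[Si](C(C)C)(C(C)C)C(C)C
F6 | step 11 | (2R,3R)-2-[2,4-bis(methoxymethoxy)phenyl]-3-hydroxy-7-(methoxymethoxy)-8-[(2R)-5-methyl-2-(prop-1-en-2-yl)hex-4-en-1-yl]-5-[(triisopropylsilyl)oxy]-2,3-dihydro-4H-chromen-4-one | C=C(C)[C@H](CC=C(C)C)Cc1c(OCOC)cc(O[Si](C(C)C)(C(C)C)C(C)C)c2c1O[C@H](c1ccc(OCOC)cc1OCOC)[C@@H](O)C2=O
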